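**Target:** Alternarin A. Ring numbering used below: drimane numbering for the decalin (C1–C12, C13 = ketone carbon), and C1′–C5′ for the cyclopentenone (C4′ = carbinol carbon).

## Retrosynthetic overview
1. Disconnect the thioether C–S bond and the 2′-CH2 group by a Morita–Baylis–Hillman hydroxymethylation then bromide/thiol displacement.
2. Disconnect C13–C4′ by dithiane umpolung: decalin-CH2-CHO plus a cyclopentene-1,4-dione mono-ketal.
3. Form the 8(12)-methylene late, by Wittig methylenation of a C8 ketone.
4. Build the C8-ketone trans-decalin in one Ti(III) radical cascade from an epoxy-keto-enoate. The C4 radical closes ring A (6-endo) and the C10 radical closes ring B (6-exo Giese), setting C3, C5, C9 and C10.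
5. The cascade substrate comes from (E)-geranylacetone (alkyne carboalumination plus conjugate addition to MVK), Shi epoxidation, and aldol condensation with ethyl glyoxylate.

**Assumptions (one line):** the C4′ epimers (about 1:1) are separable by HPLC and the natural (4′R) epimer is identified by comparison with the natural product; homoprenyl bromide, cyclopentene-1,4-dione, ethyl glyoxylate and (S)-methyl glycidate are commercial.

## Route

**Step 1**
Reactants: 1 (5-bromo-2-methylpent-2-ene), 2 (lithium acetylide–ethylenediamine complex)
Product: 3 (6-methylhept-5-en-1-yne)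
Conditions: DMSO, 15 °C to rt
Reagents that add atoms: none (acetylide is compound 2)
Why: SN2 alkylation of a primary bromide by acetylide gives the terminal alkyne, with the trisubstituted alkene untouched.

**Step 2**
Reactants: 3, 4 (methyl vinyl ketone)
Product: 5 ((E)-6,10-dimethylundeca-5,9-dien-2-one, geranylacetone)
Conditions: Me3Al, Cp2ZrCl2 (10 mol%), ClCH2CH2Cl, 0 °C to rt; then Ni(acac)2 (5 mol%), DIBAL (cat.), MVK, THF, 0 °C
Reagents that add atoms: trimethylaluminium, C[Al](C)C (supplies the vinylic CH3)
Why: Negishi Zr-catalysed carboalumination is a syn carbometalation that sets the (E)-trisubstituted alkene. The alkenylalane then undergoes Ni-catalysed 1,4-addition to MVK, giving the C5–C6 bond and the C8 methyl ketone.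

**Step 3**
Reactants: 5
Product: 6 ((5E,9S)-9,10-epoxy-6,10-dimethylundec-5-en-2-one)
Conditions: L-fructose-derived Shi ketone (30 mol%), Oxone, K2CO3, Bu4NHSO4, MeCN/DMM/aq. buffer pH 10.5, 0 °C
Reagents that add atoms: Oxone, KHSO5 (OOS(=O)(=O)[O-].[K+]), supplies the epoxide O
Why: Shi asymmetric dioxirane epoxidation prefers the more accessible terminal trisubstituted alkene and sets C3 as (S), which leads to the 3β-OH. The enantiomeric ketone is used if the (R)-epoxide is obtained.

**Step 4**
Reactants: 6, 7 (ethyl glyoxylate)
Product: 8 (aldol adduct, mixture at CH-OH)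
Conditions: LDA, THF, −78 °C; then 7 (freshly cracked), −78 °C
Reagents that add atoms: none (7 is a numbered reactant)
Why: Kinetic deprotonation of the methyl ketone at CH3 (future C9) and aldol addition to glyoxylate install C11 and the C13 ester carbon. The epoxide survives at −78 °C.

**Step 5**
Reactants: 8
Product: 9 (ethyl (2E,7E,11S)-11,12-epoxy-8,12-dimethyl-4-oxotrideca-2,7-dienoate)
Conditions: MsCl, Et3N, CH2Cl2, 0 °C; then DBU, rt
Reagents that add atoms: none
Why: Mesylation then E1cB elimination (enolisable ketone, mild base) gives the (E)-4-oxo-2-enoate, the Michael acceptor for the cascade. No new stereocentre is formed.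

**Step 6**
Reactants: 9
Product: 10 (ethyl 2-(3β-hydroxy-4,4,10β-trimethyl-8-oxo-5α,9α-trans-decalin-9-yl)acetate; drimane numbering)
Conditions: Cp2TiCl2 (20 mol%), Mn dust, 2,4,6-collidine, TMSCl, THF, rt; then 1 M HCl
Reagents that add atoms: none
Why: Proposed new method: Cp2TiCl opens the epoxide to the tertiary C4 radical (O–Ti at C3). It closes ring A by 6-endo attack on C5, and the resulting tertiary C10 radical closes ring B by 6-exo Giese addition to C9 of the 4-oxo-enoate. That is a nucleophilic radical on a polarity-matched electron-poor alkene, and the α-ester radical is reduced by Ti(III) and protonated by collidinium. The closest known reactions are Cp2TiCl-catalysed epoxypolyene cyclisation and Ti(III) radical cyclisation onto enones. Chair-like transition states give the trans A/B fusion with 10β-Me and 5α-H, the (S)-epoxide fixes 3β-O, and C9 sits α to the C8 ketone and equilibrates to the equatorial C11.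

**Step 7**
Reactants: 10
Product: 11 (ethyl 2-(3β-hydroxy-4,4,10β-trimethyl-8-methylene-trans-decalin-9α-H-yl)acetate)
Conditions: Ph3P=CH2 (from Ph3PCH3Br, KOt-Bu, 3 equiv), THF, 0 °C to rt
Reagents that add atoms: methyltriphenylphosphonium bromide, C[P+](c1ccccc1)(c1ccccc1)c1ccccc1.[Br-] (supplies =CH2)
Why: Wittig methylenation is chemoselective for the ketone over the ester and tolerates the free 3-OH. Any C9 epimer equilibrates to the natural configuration via the enolate before the ketone is consumed, and C9 is locked afterwards.

**Step 8**
Reactants: 11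
Product: 12 (2-(3β-hydroxy-8-methylene-drimanyl-9)acetaldehyde: C9–CH2–CHO)
Conditions: DIBAL-H (2.3 equiv), CH2Cl2, −78 °C
Reagents that add atoms: none
Why: Partial DIBAL reduction of the ester to the aldehyde; the extra equivalent is consumed by the free OH, and the stereocentres are unaffected.

**Step 9**
Reactants: 12, 13 (propane-1,3-dithiol)
Product: 14 (2-[(drimanyl)methyl]-1,3-dithiane)
Conditions: I2 (5 mol%), CH2Cl2, 0 °C to rt
Reagents that add atoms: none (13 is a numbered reactant)
Why: Mild iodine-catalysed thioacetalisation avoids acid-promoted isomerisation of the exocyclic alkene. This is the Corey–Seebach precursor for the C13 acyl anion.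

**Step 10**
Reactants: 15 (cyclopent-2-ene-1,4-dione)
Product: 16 (4,4-dimethoxycyclopent-2-en-1-one)
Conditions: HC(OMe)3 (1.0 equiv), MeOH, TsOH (cat.), rt
Reagents that add atoms: trimethyl orthoformate, COC(OC)OC (supplies the two OMe groups)
Why: Monoketalisation of the symmetrical enedione masks one carbonyl, so the nucleophile is directed to 1,2-addition at the other.

**Step 11**
Reactants: 14, 16
Product: 17 (tertiary allylic alcohol–dithiane–ketal adduct, C4′ epimers)
Conditions: n-BuLi (2.2 equiv), THF, −78 to −20 °C; then 16, −78 °C
Reagents that add atoms: none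
Why: 2-Lithio-2-alkyl-1,3-dithiane (the extra equivalent of base covers the 3-OH) adds 1,2 to the enone carbonyl of 16, forming the C13–C4′ bond. The new C4′ carbinol centre forms about 1:1 because the decalin stereocentres are four bonds away.

**Step 12**
Reactants: 17
Product: 18 ((4′R)-4′-hydroxy-4′-acyl-cyclopent-2-en-1-one; decalin-CH2-C(=O)-C4′)
Conditions: PIFA, MeCN–H2O (9:1), 0 °C; then preparative HPLC to separate C4′ epimers
Reagents that add atoms: water, O (supplies the ketone O)
Why: PIFA oxidatively cleaves the dithioacetal to the C13 ketone, and the TFA generated hydrolyses the allylic ketal to the C1′ enone. The natural (4′R) epimer is isolated, and quaternary C4′ cannot epimerise afterwards.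

**Step 13**
Reactants: 18, 19 (formaldehyde)
Product: 20 (2′-hydroxymethyl enone, Morita–Baylis–Hillman adduct)
Conditions: 37% aq. HCHO, PMe3 (10 mol%), THF–H2O, rt
Reagents that add atoms: none (19 is a numbered reactant)
Why: Phosphine-catalysed Morita–Baylis–Hillman hydroxymethylation occurs only at the α-carbon (C2′) of the enone, installing the CH2 that will carry sulfur. No stereocentre is created or disturbed.

**Step 14**
Reactants: 20
Product: 21 (2′-bromomethyl enone)
Conditions: PPh3, CBr4, CH2Cl2, 0 °C
Reagents that add atoms: carbon tetrabromide, BrC(Br)(Br)Br (supplies Br)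
Why: Appel bromination is selective for the unhindered primary allylic OH over the hindered 3-OH and the tertiary 4′-OH.

**Step 15**
Reactants: 22 ((S)-methyl glycidate)
Product: 23 (methyl (R)-3-(acetylthio)-2-hydroxypropanoate)
Conditions: AcSH, neat, 0 °C to rt
Reagents that add atoms: thioacetic acid, CC(=O)S
Why: SN2 opening at the terminal epoxide carbon leaves C2 untouched. The descriptor changes from S to R only because sulfur outranks the ester in CIP priority, so the (R)-thioglycerate stereocentre is set from the glycidate.

**Step 16**
Reactants: 23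
Product: 24 (methyl (R)-2-hydroxy-3-mercaptopropanoate)
Conditions: HCl (cat.), MeOH, 0 °C to rt, under N2
Reagents that add atoms: none
Why: Acid methanolysis removes the thioacetate without base-induced racemisation or disulfide formation.

**Step 17**
Reactants: 21, 24
Product: 25 (Alternarin A)
Conditions: Et3N (1.1 equiv), CH2Cl2, −20 to 0 °C
Reagents that add atoms: none (24 is a numbered reactant)
Why: Thiolate SN2 displacement of the allylic bromide (or an SN2′/SN2′ pair giving the same product) forms the CH2–S–CH2 linkage; all stereocentres are untouched.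

## Compound list
1 | 5-bromo-2-methylpent-2-ene | CC(C)=CCCBr | starting material
2 | lithium acetylide–ethylenediamine complex | [Li+].C#[C-].NCCN | starting material
3 | 6-methylhept-5-en-1-yne | C#CCCC=C(C)C | intermediate
4 | methyl vinyl ketone | C=CC(C)=O | starting material
5 | (E)-geranylacetone | CC(C)=CCC/C(C)=C/CCC(C)=O | intermediate
6 | (5E,9S)-9,10-epoxy-6,10-dimethylundec-5-en-2-one | CC1(C)O[C@H]1CC/C(C)=C/CCC(C)=O | intermediate
7 | ethyl glyoxylate | CCOC(=O)C=O | starting material
8 | aldol adduct (mixture at CH-OH) | CC1(C)O[C@H]1CC/C(C)=C/CCC(=O)CC(O)C(=O)OCC | intermediate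
9 | epoxy 4-oxo-2-enoate | CC1(C)O[C@H]1CC/C(C)=C/CCC(=O)/C=C/C(=O)OCC | intermediate
10 | 8-oxo decalin ethyl ester | O=C1CC[C@H]2C(C)(C)[C@@H](O)CC[C@]2(C)[C@H]1CC(=O)OCC | intermediate
11 | 8-methylene decalin ethyl ester | C=C1CC[C@H]2C(C)(C)[C@@H](O)CC[C@]2(C)[C@H]1CC(=O)OCC | intermediate
12 | decalin acetaldehyde | C=C1CC[C@H]2C(C)(C)[C@@H](O)CC[C@]2(C)[C@H]1CC=O | intermediate
13 | propane-1,3-dithiol | SCCCS | starting material
14 | decalin-CH2-dithiane | C=C1CC[C@H]2C(C)(C)[C@@H](O)CC[C@]2(C)[C@H]1CC1SCCCS1 | intermediate
15 | cyclopent-2-ene-1,4-dione | O=C1C=CC(=O)C1 | starting material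
16 | 4,4-dimethoxycyclopent-2-en-1-one | COC1(OC)CC(=O)C=C1 | intermediate
17 | dithiane–ketal adduct (C4′ epimers) | C=C1CC[C@H]2C(C)(C)[C@@H](O)CC[C@]2(C)[C@H]1CC1(SCCCS1)C1(O)C=CC(OC)(OC)C1 | intermediate
18 | (4′R)-4′-hydroxy-4′-acyl cyclopentenone | C=C1CC[C@H]2C(C)(C)[C@@H](O)CC[C@]2(C)[C@H]1CC(=O)[C@]1(O)C=CC(=O)C1 | intermediate
19 | formaldehyde | C=O | starting material
20 | Morita–Baylis–Hillman adduct | C=C1CC[C@H]2C(C)(C)[C@@H](O)CC[C@]2(C)[C@H]1CC(=O)[C@]1(O)C=C(CO)C(=O)C1 | intermediate
21 | allylic bromide | C=C1CC[C@H]2C(C)(C)[C@@H](O)CC[C@]2(C)[C@H]1CC(=O)[C@]1(O)C=C(CBr)C(=O)C1 | intermediate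
22 | methyl (S)-glycidate | COC(=O)[C@@H]1CO1 | starting material
23 | methyl (R)-3-(acetylthio)-2-hydroxypropanoate | COC(=O)[C@@H](O)CSC(C)=O | intermediate
24 | methyl (R)-2-hydroxy-3-mercaptopropanoate | COC(=O)[C@@H](O)CS | intermediate
25 | Alternarin A | C=C1CC[C@H]2C(C)(C)[C@@H](O)CC[C@]2(C)[C@H]1CC(=O)[C@]1(O)C=C(CSC[C@H](O)C(=O)OC)C(=O)C1 | target

## Totals
- **Total steps:** 17.
- **Longest linear sequence:** 14 steps (1→2→3→4→5→6→7→8→9→11→12→13→14→17).

## Three steps most likely to fail
1. **Step 6 (Ti(III) cascade onto the oxo-enoate).** Ti(III) may reduce the electron-poor acceptor directly, and the ring fusion may be only partly trans.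
   - Fallback: use a conventional epoxyfarnesyl-type substrate ending in a trisubstituted alkene. Build it by iterative Johnson–Claisen chain extension of 3-(silyloxy)propanal and a Wittig terminus. Run the standard Cp2TiCl epoxypolyene cyclisation, which gives the exocyclic methylene directly, then oxidise the C13 alcohol to reach aldehyde 12.
2. **Step 13 (Morita–Baylis–Hillman hydroxymethylation).** The β-carbon (C3′) is next to the quaternary carbinol, so nucleophilic catalysts attack it slowly.
   - Fallback: install the CH2OR group before ring formation. Lithiate 2-methyl-3-(silyloxymethyl)furan and add it to aldehyde 12. Then oxidise the furan with singlet oxygen/Me2S to the cis-enedione, oxidise the carbinol to the ketone, and close the ring by intramolecular aldol. This builds the 2′-CH2OR cyclopentenone without an enone hydroxymethylation.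
3. **Step 11 (dithiane addition and C4′ control).** 1,4-addition competes with 1,2-addition, and C4′ forms about 1:1, so the yield of the natural epimer is at most about half.
   - Fallback: form C13–C4′ by Cp2TiCl-mediated ketyl cross-pinacol coupling of aldehyde 12 with 16. Then oxidise the secondary carbinol of the resulting diol to the ketone (DMP), leaving the tertiary alcohol.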